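All runs are calculated on assumed constants; the scatter is artificial.

Take one percent of the substrate charged as your unit and count coupling partner in equivalents of substrate, and two runs nearly line up: Wednesday's run, at 1.67 equivalents, holds 29.4% substrate at 4.00 d, and Monday's run, at 1.70 equivalents, holds 28.4%, although their substrate charges differ.

| flask | substrate | coupling partner | initiator | remark | time |
|---|---|---|---|---|---|
| Monday's | 20 mM | 34 mM | 0.11 mM | run made earlier |  |
| Thursday's | 20 mM | 75 mM | 0.11 mM | run made earlier |  |
| Wednesday's | 30 mM | 50 mM | 0.11 mM | run made earlier |  |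
| flask | 20 mM | 50.0 mM | 0.11 mM |  | 3.0 d |

| run | time / d | target / % | substrate / % |
|---|---|---|---|
| Monday's | 0.625 | 26.9 | 74.4 |
| Monday's | 1.25 | 41.4 | 57.7 |
| Monday's | 1.67 | 49.2 | 50.5 |
| Monday's | 2.50 | 61.1 | 40.3 |
| Monday's | 3.00 | 65.2 | 35.0 |
| Monday's | 4.00 | 71.6 | 28.4 |
| Thursday's | 0.250 | 25.7 | 75.4 |
| Thursday's | 0.500 | 41.4 | 59.2 |
| Thursday's | 0.833 | 55.8 | 43.7 |
| Thursday's | 1.25 | 67.3 | 33.2 |
| Thursday's | 2.00 | 80.2 | 18.7 |
| Thursday's | 4.00 | 94.0 | 6.4 |
| Wednesday's | 0.250 | 12.8 | 87.4 |
| Wednesday's | 0.500 | 22.4 | 77.3 |
| Wednesday's | 1.04 | 37.2 | 63.4 |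
| Wednesday's | 2.08 | 54.4 | 46.0 |
| Wednesday's | 4.00 | 71.2 | 29.4 |

(standard deviation of a reading: 0.5 percentage points)

- how much target the flask holds at 3.0 d, in percent of the substrate charged
- how much substrate the flask holds at 3.0 d, in percent of the substrate charged



The flask gets 2.50 equivalents of coupling partner, so substrate is the limiting reagent. The readings give its ledger two entries, target and substrate still there, and Monday's pair at 3.00 d adds to 100%. So you reckon the substrate entry and take target as the remainder.

Let a be the substrate fraction left, r the equivalents charged and x = r − 1, so that x + a equivalents of coupling partner stand in the flask, and suppose substrate loses the share (x + a)/τ of itself per day. Integrated, τ = x t / ln((x + a)/(r a)). Monday's first reading gives 3.30 d, less than its last, 3.93 d, so I use late readings, near the conversion the flask should reach. With Thursday's 3.84 d and Wednesday's 3.96 d, the mean is 3.91 d. This is the coupling time: with one equivalent of coupling partner standing, substrate loses the share one over τ of itself per day. Solved for a in the flask at 3.0 d, my reckoning gives 21.7% substrate and 78.3% target.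

The forecast says 77.5% target and 22.5% substrate, in its words “Slightly tuned against Monday and Thursday”, which puts its substrate 0.80 percentage points above mine.

The flask gives 77.8% target and 22.1% substrate, which read backward is a coupling time of 3.96 d.

    initiator → 2 initiating radical (k = 2.90 × 10⁻⁵ min⁻¹)
    substrate + initiating radical → chain carrier (k = 44000 M⁻¹ s⁻¹)
    coupling partner + chain carrier ⇌ target + initiating radical (K = 0.280, k = 21000 M⁻¹ s⁻¹)
    2 initiating radical → ended chains A (k = 2.00 × 10⁶ M⁻¹ s⁻¹)
    2 chain carrier → ended chains B (k = 1.40 × 10⁹ M⁻¹ s⁻¹)

Over 3.0 d initiator fed initiating radical and kept 88.2% of its charge, while substrate took up initiating radical to chain carrier, half of that turnover being done by 0.710 d. Chain carrier met coupling partner, of which 69% of its own charge stood at 3.0 d, to give target, and ended chains B held 0.129% of the substrate charged, which closes the ledger. Carried to the neighbour charged with 12 mM of coupling partner, 0.600 equivalents, τ gives 71.6% substrate. That neighbour holds 68.5% substrate and 31.4% target at 3.0 d.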